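Left-handed product, counted in percent of both substrates together, is what this meeting had to forecast for two flasks.

| flask | left-handed substrate | right-handed substrate | reagent | remark | time |
|---|---|---|---|---|---|
| gamma | 0.25 M | 0.25 M | 1 M | run made earlier |  |
| beta | 1 M | 1 M | 1 M | run made earlier |  |
| delta | 0.50 M | 0.50 M | 0.50 M | run made earlier |  |
| midnight | 0.50 M | 0.50 M | 1.00 M |  | 3.0 h |
| dusk | 0.50 M | 0.50 M | 1.00 M |  | 1.0 h |

| run | time / h | left-handed product / % | left-handed substrate / % |
|---|---|---|---|
| gamma | 0.667 | 7.4 | 30.8 |
| gamma | 1.33 | 10.2 | 30.3 |
| gamma | 2.00 | 15.0 | 27.0 |
| gamma | 3.00 | 18.0 | 23.6 |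
| gamma | 4.00 | 21.1 | 22.5 |
| beta | 0.333 | 6.3 | 35.3 |
| beta | 0.833 | 7.0 | 31.9 |
| beta | 1.50 | 10.8 | 31.6 |
| beta | 2.50 | 12.7 | 27.4 |
| beta | 4.00 | 17.1 | 25.2 |
| delta | 0.333 | 3.8 | 35.7 |
| delta | 0.833 | 6.8 | 34.6 |
| delta | 1.50 | 6.0 | 33.7 |
| delta | 2.50 | 7.4 | 31.8 |
| delta | 4.00 | 9.8 | 29.7 |

(standard deviation of a reading: 1 percentage point)

- reagent is single-handed; left-handed substrate and right-handed substrate are mirror images of each other, charged as a racemate, each of them at the stated concentration
- the handed part of reagent does not stay in what it makes, so the products of the two hands are mirror images too

1. the winner by amount of left-handed product, in percent of the left-handed substrate and right-handed substrate together charged; "neither" if no more than 2 percentage points parts them (midnight / dusk / neither)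
2. how much left-handed product is there at the end, in percent of the left-handed substrate and right-handed substrate together charged: midnight
3. how much left-handed product is there at the end, in percent of the left-handed substrate and right-handed substrate together charged: dusk

Minutes. The chair observed that after its first reading left-handed product climbs in each run roughly along a straight line. A colleague compared the runs over equal spans: beta, with 1 M of reagent and 1 M of each substrate, gained 11 percentage points between its first and last readings, about twice the 6 points of delta, with 0.50 M of reagent and 0.50 M of each substrate. Since those two runs differ in both settings, she turned to gamma, which has the reagent of beta but 0.25 M of each substrate and gained 14 points in 3.33 h, and she argued from it that the percent gain follows the reagent.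

The chair then reckoned separately. Delta has the substrate charge of midnight and dusk, so the chair drew a straight line through its first and last readings and multiplied it by the reagent ratio, 2.00. That line reaches 16.3% at midnight's 3.0 h and 9.78% at dusk's 1.0 h. This L(t), the reagent-scaled delta line, favours midnight by more than the margin of 2 points.

The forecast's author, arguing that the new conditions “lie midway between gamma and beta”, gave 16% for midnight and 9% for dusk, with midnight the winner. The chair's dusk figure stood higher than the forecast's.

The flasks gave 17.1% in midnight and 8.68% in dusk, so midnight won; L(t) stood 0.80 points below the first and 1.1 points above the second.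

    reagent + left-handed substrate → left-handed product (k = 0.00680 M⁻¹ min⁻¹)
    left-handed product ⇌ right-handed product (k = 0.0230 min⁻¹)
    left-handed substrate ⇌ achiral form (K = 0.690, k = 0.260 min⁻¹)
    right-handed substrate ⇌ achiral form (K = 0.690, k = 0.260 min⁻¹)
    reagent + right-handed substrate → right-handed product (k = 1.00 × 10⁻⁴ M⁻¹ min⁻¹)

In midnight, reagent turned left-handed substrate into left-handed product while that product became right-handed product (racemisation), with a forward half-life of 0.50 h, short against 3.0 h. Meanwhile in midnight, the achiral form held 20.9% at 1.50 h and 17.6% at 3.00 h. For dusk left until 1.5 h, L(t) reads 11.4%, and that flask held 11.2% of left-handed product.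

The earlier runs and the new flask stem from a simulated flask from invented constants; the scatter is artificial.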